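Slow chemistry turns the question into one of position: with 25 mM of partner, Sunday's single product rises through every reading up to 120 min, so each new flask is placed on that curve.

| setting | Sunday's | Tuesday's | south-west | south |
|---|---|---|---|---|
| substrate | 3.5 mM | 5.6 mM | 3.0 mM | 10 mM |
| partner | 25 mM | 25 mM | 25.0 mM | 25.0 mM |
| remark | run made earlier | run made earlier |  |  |
| time |  |  | 3.0 h | 2.0 h |

| Sunday's: time / min | Sunday's: single product / % | Tuesday's: time / min | Tuesday's: single product / % |
|---|---|---|---|
| 10.0 | 6.5 | 10.0 | 6.7 |
| 20.0 | 14.1 | 20.0 | 13.5 |
| 30.0 | 19.8 | 30.0 | 18.6 |
| 60.0 | 30.4 | 60.0 | 30.2 |
| 120 | 38.0 | 120 | 38.2 |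

(readings scatter by 0.5 percentage points)

- the winner by amount of single product, in percent of the substrate charged; "neither" if no more than 2 percentage points parts them (south-west / south / neither)
- how much single product is there at the end, in percent of the substrate charged: south-west
- how much single product is there at the end, in percent of the substrate charged: south

- amounts and yields of by-product count crystals too
- given per volume of solution although it is solid: crystals
- the numbers in the tables scatter with a standard deviation of 0.5 percentage points
- steps under discussion: substrate -> decomposition product; single product -> over-reaction product; crystals <-> by-product; substrate + partner -> single product + by-product; partner + bis adduct -> triple product + by-product; partner + single product -> bis adduct + by-product; partner + triple product -> tetra adduct + by-product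

Between the two earlier runs, at equal partner, substrate charge shows little in percent: Tuesday's is 1.60 times Sunday's, yet the last readings differ by 0.2 percentage points, within the scatter, as in a pseudo-first-order reaction. Partner and time are taken to act as a product. South is reckoned to use one partner per single product and one more for further adducts, 7.60 mM by the end. Replacing its falling partner by the mean gives 21.2 mM. South's 2.0 h then count as 102 min on the partner clock, the time multiplied by mean partner and divided by the earlier runs' 25 mM. Dropping the adduct allowance moves this by 9.12 min, worth 1.2 points on the line through Sunday's last two readings. That line puts south 2.3 points below 38.0%, and the bending curve perhaps half that, so this reckoning gives 36.8%. South-west's clock reads 172 min, beyond the readings, on a curve gaining 11 points in 30.0 min and then 7.6 points in 60.0 min. Taking south-west near 38.0%, the gap is 1.1 points against a margin of 2 points: neither.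

The forecast says south-west, with 39% (35% to 42%) against 36% (31% to 39.5%): “South-west should win, but only narrowly”.

The flask gives neither: south-west 37.2%, south 37.0%.

    substrate → decomposition product (k = 2.10 × 10⁻⁷ s⁻¹)
    single product → over-reaction product (k = 4.20 × 10⁻⁵ s⁻¹)
    crystals ⇌ by-product, rate k3*(cs3 - [by-product]) while solid is left; crystals form when [by-product] > cs3 (solubility = 5.90 mM, k = 0.0200 s⁻¹)
    substrate + partner → single product + by-product (k = 0.00550 M⁻¹ s⁻¹)
    partner + bis adduct → triple product + by-product (k = 0.00240 M⁻¹ s⁻¹)
    partner + single product → bis adduct + by-product (k = 0.00310 M⁻¹ s⁻¹)
    partner + triple product → tetra adduct + by-product (k = 0.00200 M⁻¹ s⁻¹)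

In south, 43.3% of the substrate still stood at 2.00 h, and single product was being made 1.18 times faster than used. South-west, with 25% of its substrate at 3.00 h, held 18.7% bis adduct. South's partner ended at 72.0% of its charge, so its clock reads 103 min. South read at 30 min, with 91% of its partner left, has a clock of 28.7 min, which on Sunday's readings gives 19.0%; the computed value is 18.9%.

(The runs were computed from invented constants; the scatter is artificial.)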